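Readings and results were computed with constants of no real substance; scatter was added.

A closed, stirred vessel holds G and J with L as catalyst, and the alder run differs from the maple run in [L] alone, 0.480 mM against 2.40 mM.

| setting | maple | larch | alder |
|---|---|---|---|
| G | 120 mM | 120 mM | 120 mM |
| J | 300 mM | 150 mM | 300 mM |
| L | 2.40 mM | 2.40 mM | 0.480 mM |
| time |  |  | 8.8 min |

- maple run (time / min: [X] / mM): 1.1: 19.3; 2.2: 36.5; 3.3: 51.1; 4.4: 62.7; 5.5: 73.2; 6.6: 81.1; 7.7: 86.4; 8.8: 89.8
- larch run (time / min: [X] / mM): 1.1: 12.1; 2.2: 23.5; 3.3: 32.3; 4.4: 40.7; 5.5: 46.7; 6.6: 51.6; 7.7: 56.7; 8.8: 60.7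

(standard deviation of a reading: 0.4 mM)

- the power of [J] that the first rate follows, about the charge of the maple run; measure it at two percent of G made into X
- X in the alder run at 8.8 min, as a share of the G charged

- Overall: G + J -> X, with L as catalyst.
- Constant volume, constant temperature.
- A reading of a species includes what of it is bound.
- An order is taken over about fifteen percent of the charge, up and down.

At the first reading, 1.1 min, the maple run holds 19.3 mM of X and the larch run 12.1 mM, a ratio of 0.627 for half the [J]. My reckoning reads from this an average power of 0.674 between 150 mM and 300 mM of J.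

For alder, count turnovers. The quantity to carry is the X made per L charged per minute over the first maple interval, the turnover frequency 7.31 min⁻¹. My reckoning assumes that this rate per L carries over to alder's [L]; maple and larch share 2.40 mM, so neither tests it.

The maple run makes X at 17.5 mM min⁻¹ over its first interval and at 3.09 mM min⁻¹ over its last, slower, so on this assumption alder holding the first frequency for its whole time gives a ceiling:

ceiling = 7.31 min⁻¹ × 0.480 mM × 8.8 min = 30.9 mM, or 25.7 % of G

Maple's whole-run average is 4.25 min⁻¹, taken as far as 89.8 mM of X, and it gives a floor: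

floor = 4.25 min⁻¹ × 0.480 mM × 8.8 min = 18.0 mM, or 15.0 % of G

The bracket tightens if equal [L]·t means equal progress. Alder's 8.8 min then matches maple at this time:

1.76 min

Between the first two maple readings, that time gives 29.6 mM, or 24.7 % of G.

The forecast gives 23.5 % (from 14 % to 33 %) and an order of 0.6 (from 0.35 to 0.85), on the ground that “a fifth of the catalyst over 8.8 min equals maple at 1.76 min”. Its 23.5 % stands inside the bracket, lower than my figure, and its order is lower than my 0.674.

The simulation gives 22.1 % and an order of 0.56, so alder lies inside the bracket, 2.6 percentage points lower than my figure.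

    L + G ⇌ LG, settled at all times (6.650 M⁻¹)
    LG + J ⇌ LGJ, settled at all times (27.70 M⁻¹)
    LGJ → X + L (17.16 min⁻¹)
    2 G ⇌ G2, settled at all times (181.0 M⁻¹)
    X → Ez (0.03372 min⁻¹)

The step X → Ez has the constant 0.0337 min⁻¹; constant times time is 0.297 over alder's 8.8 min against 0.0593 over maple's 1.76 min. Alder's standing X comes to 6.29 min⁻¹ per L on average over its time, lower than the carried 7.31 min⁻¹. The same count on the larch run, at two percent of maple's G turned, gives 4.91 min⁻¹.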